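The constants of this flask are unknown, so they have to be read from the south run, which is this same flask followed through its first minutes.

| setting | south | flask |
|---|---|---|
| electrophile | 0.34 M | 0.34 M |
| free base | 0.102 M | 0.102 M |
| protonated nucleophile | 0.442 M | 0.442 M |
| remark | the very flask that is asked about, followed so far |  |
| time |  | 50 min |

south run (percent of the electrophile charged)

| time / min | electrophile / % | target / % |
|---|---|---|
| 0.500 | 85 | 15 |
| 1.50 | 81 | 12 |
| 3.00 | 73 | 12 |
| 4.00 | 74 | 14 |
| 6.00 | 64 | 12 |
| 8.00 | 58 | 13 |
| 10.0 | 53 | 7 |

(readings scatter by 2 percentage points)

- part of the electrophile that has reacted at 50 min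
- share of the unused nucleophile that is free and not bound as protonated nucleophile, at 50 min

Two chemists agree on the opening: electrophile drops to 85% of the charge by 0.500 min, and target then hovers near 12%. They part over what follows.

The first draws a straight line: a fixed slice of the charge goes each minute, 0.0337 min⁻¹. That line reaches zero at 25.7 min, so she expects 100% reacted.

The second answers that a step fed by a flat target takes a fixed share of the electrophile still there, which is the pseudo-first-order picture. Her loss constant, the share of remaining electrophile lost per minute, read from the first and last readings with their scatter, is 0.0497 min⁻¹. It leaves 7.25% at the asked time.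

The readings do not separate them: at 6.00 min the line says 66.5% and the curve 64.7%, with a scatter of 2 percentage points.

The forecast sides with the curve, since “this fits the intermediate points as first order”, and gives 93% reacted; its 1% free it calls a guess.

    acid set free + free base ⇌ salt of the base, settled at all times (K = 1.20 × 10⁵ M⁻¹)
    electrophile + nucleophile → acid set free + target (k = 7.40 M⁻¹ min⁻¹)
    electrophile + target → side product (k = 0.670 M⁻¹ min⁻¹)
    crystals ⇌ acid set free, rate k4*(cs4 - [acid set free]) while solid is left; crystals form when [acid set free] > cs4 (solubility = 4.70 mM, k = 0.720 min⁻¹)
    nucleophile + acid set free ⇌ protonated nucleophile, settled at all times (K = 8900 M⁻¹)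

The flask gives 91.3% reacted and 1.50% free. At 5.00 min the line says 69.8% against 67.5%, but at 25.0 min it says 2.47% against 29.2%. From that state the loss constant gives 8.43% at 50.0 min, and the flask holds 8.66%. In this flask electrophile goes by two steps, with nucleophile and with target, and their shares per minute at 50.0 min add to 0.0540 min⁻¹, against the 0.0497 min⁻¹ read from the south run. In the neighbour flask with 0.14 M electrophile the same two shares add to 0.0890 min⁻¹ at 50.0 min, and that flask holds 1.7% of its electrophile.

The readings stem from a simulated flask for substances that don't exist, and the scatter is random.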